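**Retrosynthetic overview**
- The target is the (1R,3aS,4R,6aS) unsymmetrical 2,6-diaryl-3,7-dioxabicyclo[3.3.0]octane; the last operation only unmasks the phenol from its benzyl ether.
- Key disconnection: the C3a–C6a (C–C) and C4–O5 (C–O) bonds are cut together, back to an acyclic epoxy cinnamyl ether. In the forward sense, Ti(III) epoxide opening and 5-exo radical cyclisation close the first oxolane (C1/O2/C3/C3a/C6a). Iodine-triggered benzylic cation capture by the freed CH2O then closes the second (C3a/C4/O5/C6/C6a) in the same flask.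
- Only the benzylic ether carbon (future C1) is set beforehand; it relays to C6a, C3a and C4. The oxirane stereocentre is sacrificial.
- The epoxy ether comes from Williamson union of an erythro aryl epoxy alcohol with 3,4,5-trimethoxycinnamyl bromide. The epoxy alcohol comes from vinyl Grignard addition to O-benzylsyringaldehyde and Sharpless kinetic resolution; the bromide from methyl 3,4,5-trimethoxycinnamate.

Assumption: 4-(benzyloxy)-3,5-dimethoxybenzaldehyde and methyl (E)-3,4,5-trimethoxycinnamate are bought as inexpensive catalogue chemicals.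

**Step 1**
Reactants: 1 4-(benzyloxy)-3,5-dimethoxybenzaldehyde; 2 vinylmagnesium bromide
Product: 3 rac-1-[4-(benzyloxy)-3,5-dimethoxyphenyl]prop-2-en-1-ol
Conditions: CH2=CHMgBr (1.3 equiv), THF, −78 → 0 °C; aq NH4Cl
Reagents that add atoms: vinylmagnesium bromide (compound 2), C=C[Mg]Br
Why: Grignard 1,2-addition to a non-enolisable aryl aldehyde gives the racemic aryl vinyl carbinol, whose stereocentre is resolved in step 2.

**Step 2**
Reactants: 3 rac-1-[4-(benzyloxy)-3,5-dimethoxyphenyl]prop-2-en-1-ol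
Product: 4 (S)-[4-(benzyloxy)-3,5-dimethoxyphenyl][(2R)-oxiran-2-yl]methanol (erythro epoxy alcohol)
Conditions: Ti(OiPr)4 (0.2 equiv), L-(+)-DIPT (0.3 equiv), t-BuOOH (0.45 equiv), 4 Å MS, CH2Cl2, −20 °C; stop at ≤45% conversion; chromatography (recrystallise if ee <98%)
Reagents that add atoms: tert-butyl hydroperoxide, CC(C)(C)OO
Why: Sharpless kinetic resolution (Ti–tartrate epoxidation): with L-(+)-DIPT the (R)-carbinol (aryl > vinyl in CIP) reacts fast and erythro-selectively, giving 4 and leaving (S)-3 behind, which fixes the benzylic C–O centre that becomes C1 (R) of the target; the descriptor reads S in 4 only because the oxiranyl carbon outranks aryl.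

**Step 3**
Reactants: 5 methyl (2E)-3-(3,4,5-trimethoxyphenyl)prop-2-enoate
Product: 6 (2E)-3-(3,4,5-trimethoxyphenyl)prop-2-en-1-ol
Conditions: DIBAL-H (2.3 equiv), CH2Cl2, −78 → 0 °C; Rochelle salt
Reagents that add atoms: none
Why: DIBAL-H 1,2-reduction of an α,β-unsaturated ester stops cleanly at the allylic alcohol and leaves the E-alkene and aryl ethers untouched.

**Step 4**
Reactants: 6 (2E)-3-(3,4,5-trimethoxyphenyl)prop-2-en-1-ol
Product: 7 5-[(1E)-3-bromoprop-1-en-1-yl]-1,2,3-trimethoxybenzene (3,4,5-trimethoxycinnamyl bromide)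
Conditions: PBr3 (0.4 equiv), Et2O, 0 °C, 30 min; used crude at once
Reagents that add atoms: phosphorus tribromide, BrP(Br)Br
Why: PBr3 bromination of a primary allylic alcohol (bromide displacement of the phosphite ester) gives the conjugated primary bromide, which is also the thermodynamic allylic isomer.

**Step 5**
Reactants: 4 (S)-[4-(benzyloxy)-3,5-dimethoxyphenyl][(2R)-oxiran-2-yl]methanol; 7 3,4,5-trimethoxycinnamyl bromide
Product: 8 (2R)-2-[(S)-[4-(benzyloxy)-3,5-dimethoxyphenyl]{[(2E)-3-(3,4,5-trimethoxyphenyl)prop-2-en-1-yl]oxy}methyl]oxirane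
Conditions: NaH (1.2 equiv), THF, 0 °C; then 7 (1.2 equiv), n-Bu4NI (0.1 equiv), 0 °C → rt
Reagents that add atoms: none
Why: Williamson ether synthesis: the sodium alkoxide of 4 is alkylated (SN2) by the reactive allylic bromide at 0 °C in aprotic medium, faster than Payne rearrangement, and the C–O bond at the stereocentre is never broken, so configuration is retained.

**Step 6 (key step)**
Reactants: 8 epoxy cinnamyl ether
Product: 11 (1R,3aS,4R,6aS)-1-[4-(benzyloxy)-3,5-dimethoxyphenyl]-4-(3,4,5-trimethoxyphenyl)tetrahydro-1H,3H-furo[3,4-c]furan, via bis-titanated oxolane 9 (not isolated), via benzylic iodide 10 (not isolated)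
Conditions: Cp2TiCl2 (2.5 equiv), Zn dust, THF, rt (green Cp2TiCl decanted from Zn and added dropwise to 8); then I2 (1.3 equiv), rt → 40 °C; aq Na2S2O3
Reagents that add atoms: none
Why: Nugent–RajanBabu titanocene(III) epoxide opening gives the β-titanoxy secondary radical (oxirane centre erased), which cyclises 5-exo-trig onto the styrene through a Beckwith–Houk chair transition state with the aryl pseudo-equatorial (2,3-trans/3,4-cis, setting C6a and C3a from C1); iodine then turns the benzylic Ti/radical centre into the iodide, whose SN1 ionisation and capture by the cis CH2O–Ti closes the second oxolane with the aryl on the convex face (sets C4), a radical–polar crossover cascade.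

**Step 7**
Reactants: 11 benzyl-protected furofuran
Product: 12 4-[(1R,3aS,4R,6aS)-4-(3,4,5-trimethoxyphenyl)tetrahydro-1H,3H-furo[3,4-c]furan-1-yl]-2,6-dimethoxyphenol (target)
Conditions: H2 (1 atm), 10% Pd/C, EtOAc, rt; stopped as soon as 11 is consumed (TLC)
Reagents that add atoms: none
Why: Catalytic hydrogenolysis cleaves the aryl benzyl ether faster than the ring benzylic C–O bonds of the furofuran under neutral, low-pressure conditions, and no stereocentre is touched.

**Compound list**
1 | 4-(benzyloxy)-3,5-dimethoxybenzaldehyde | COc1cc(C=O)cc(OC)c1OCc1ccccc1 | starting material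
2 | vinylmagnesium bromide | C=C[Mg]Br | starting material
3 | rac-1-[4-(benzyloxy)-3,5-dimethoxyphenyl]prop-2-en-1-ol | COc1cc(cc(OC)c1OCc1ccccc1)C(O)C=C | intermediate
4 | (S)-[4-(benzyloxy)-3,5-dimethoxyphenyl][(2R)-oxiran-2-yl]methanol | COc1cc(cc(OC)c1OCc1ccccc1)[C@H](O)[C@H]1CO1 | intermediate
5 | methyl (2E)-3-(3,4,5-trimethoxyphenyl)prop-2-enoate | COC(=O)/C=C/c1cc(OC)c(OC)c(OC)c1 | starting material
6 | (2E)-3-(3,4,5-trimethoxyphenyl)prop-2-en-1-ol | OC/C=C/c1cc(OC)c(OC)c(OC)c1 | intermediate
7 | 5-[(1E)-3-bromoprop-1-en-1-yl]-1,2,3-trimethoxybenzene | BrC/C=C/c1cc(OC)c(OC)c(OC)c1 | intermediate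
8 | (2R)-2-[(S)-[4-(benzyloxy)-3,5-dimethoxyphenyl]{[(2E)-3-(3,4,5-trimethoxyphenyl)prop-2-en-1-yl]oxy}methyl]oxirane | COc1cc(cc(OC)c1OCc1ccccc1)[C@H](OC/C=C/c1cc(OC)c(OC)c(OC)c1)[C@H]1CO1 | intermediate
9 | bis-titanated oxolane: (2R,3S,4S)-2-[4-(benzyloxy)-3,5-dimethoxyphenyl]oxolane carrying 3-CH2O–TiCp2Cl and 4-CH(TiCp2Cl)(3,4,5-trimethoxyphenyl); benzylic C–Ti centre unassigned; Cp written as σ-bonded C5H5 in the SMILES | COc1cc([C@@H]2OC[C@@H](C([Ti](Cl)(C3C=CC=C3)C3C=CC=C3)c3cc(OC)c(OC)c(OC)c3)[C@H]2CO[Ti](Cl)(C3C=CC=C3)C3C=CC=C3)cc(OC)c1OCc1ccccc1 | intermediate (not isolated)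
10 | benzylic iodide: (2R,3S,4S)-2-[4-(benzyloxy)-3,5-dimethoxyphenyl]oxolane carrying 3-CH2O–TiCp2Cl and 4-CH(I)(3,4,5-trimethoxyphenyl); C–I centre unassigned | COc1cc([C@@H]2OC[C@@H](C(I)c3cc(OC)c(OC)c(OC)c3)[C@H]2CO[Ti](Cl)(C3C=CC=C3)C3C=CC=C3)cc(OC)c1OCc1ccccc1 | intermediate (not isolated)
11 | (1R,3aS,4R,6aS)-1-[4-(benzyloxy)-3,5-dimethoxyphenyl]-4-(3,4,5-trimethoxyphenyl)tetrahydro-1H,3H-furo[3,4-c]furan | COc1cc([C@@H]2OC[C@@H]3[C@H]2CO[C@H]3c2cc(OC)c(OC)c(OC)c2)cc(OC)c1OCc1ccccc1 | intermediate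
12 | 4-[(1R,3aS,4R,6aS)-4-(3,4,5-trimethoxyphenyl)tetrahydro-1H,3H-furo[3,4-c]furan-1-yl]-2,6-dimethoxyphenol | COc1cc([C@@H]2OC[C@@H]3[C@H]2CO[C@H]3c2cc(OC)c(OC)c(OC)c2)cc(OC)c1O | target

**Step count**
Total: 7 steps. Longest linear sequence: 5 steps (1 → 2 → 5 → 6 → 7).

**Three steps most likely to fail, with fallbacks**

Step 6 (cascade) is the main risk. Premature trapping of the first radical by Ti(III), reduction of the benzylic radical instead of iodination, or C4/C1 epimerisation by ZnI2 or HI would all cost yield or selectivity. The fallback sets out from 8 and comes back at 11, separating the two ring closures. Cp2TiCl (2.2 equiv, THF, rt) followed by an aqueous NaH2PO4 quench instead of iodine gives the monocyclic alcohol [(2R,3S,4S)-2-[4-(benzyloxy)-3,5-dimethoxyphenyl]-4-(3,4,5-trimethoxybenzyl)oxolan-3-yl]methanol F5. DDQ (1.2 equiv, CH2Cl2, cat. AcOH, 0 °C → rt) then abstracts hydride from the trimethoxybenzyl CH2, and the cis CH2OH captures the cation to give 11. The open question there is whether DDQ attacks that CH2 in preference to the C2–H benzylic ether position.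

Step 2 (kinetic resolution) is the second risk. A terminal vinyl carbinol reacts slowly and with only moderate selectivity factor, the yield is capped below 50%, and the electron-rich benzylic alcohol is Lewis-acid sensitive. The fallback sets out from 3 and comes back at 4, using enzymatic resolution. Lipase (Amano PS or CAL-B), vinyl acetate, MTBE, 30 °C acylates the (R)-enantiomer (Kazlauskas preference: aryl large, vinyl medium). This gives (R)-1-[4-(benzyloxy)-3,5-dimethoxyphenyl]prop-2-en-1-yl acetate F1, which is separated from unreacted (S)-3. K2CO3/MeOH then gives (R)-1-[4-(benzyloxy)-3,5-dimethoxyphenyl]prop-2-en-1-ol F2. Hydroxyl-directed epoxidation (VO(acac)2 2 mol%, t-BuOOH, CH2Cl2, 0 °C) gives 4 as the major erythro isomer. Its threo epimer (S)-[4-(benzyloxy)-3,5-dimethoxyphenyl][(2S)-oxiran-2-yl]methanol F3 is removed by chromatography.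

Step 5 (etherification) is the third risk: Payne rearrangement of the epoxy alkoxide and decomposition of the electron-rich allylic bromide. The fallback sets out from 6 (with 4) and comes back at 8, replacing SN2 alkylation by Pd-catalysed allylic etherification. Alcohol 6 with ClCO2Me and pyridine (CH2Cl2, 0 °C) gives (2E)-3-(3,4,5-trimethoxyphenyl)prop-2-en-1-yl methyl carbonate F4. Pd(PPh3)4 (5 mol%) and the zinc alkoxide of 4 (Et2Zn 0.5 equiv, THF, rt) then give the linear E ether 8 by Tsuji–Trost attack at the unsubstituted allyl terminus. This avoids both the free sodium alkoxide and the bromide.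

**Further compounds**
F1 | step 2 | (R)-1-[4-(benzyloxy)-3,5-dimethoxyphenyl]prop-2-en-1-yl acetate | COc1cc(cc(OC)c1OCc1ccccc1)[C@H](OC(C)=O)C=C
F2 | step 2 | (R)-1-[4-(benzyloxy)-3,5-dimethoxyphenyl]prop-2-en-1-ol | COc1cc(cc(OC)c1OCc1ccccc1)[C@H](O)C=C
F3 | step 2 | (S)-[4-(benzyloxy)-3,5-dimethoxyphenyl][(2S)-oxiran-2-yl]methanol | COc1cc(cc(OC)c1OCc1ccccc1)[C@H](O)[C@@H]1CO1
F4 | step 5 | (2E)-3-(3,4,5-trimethoxyphenyl)prop-2-en-1-yl methyl carbonate | COC(=O)OC/C=C/c1cc(OC)c(OC)c(OC)c1
F5 | step 6 | [(2R,3S,4S)-2-[4-(benzyloxy)-3,5-dimethoxyphenyl]-4-(3,4,5-trimethoxybenzyl)oxolan-3-yl]methanol | COc1cc([C@@H]2OC[C@@H](Cc3cc(OC)c(OC)c(OC)c3)[C@H]2CO)cc(OC)c1OCc1ccccc1
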